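**Retrosynthetic overview**

1. Late disconnections: the C3–O ester bond to (2E,4E,6E)-5-methyldodeca-2,4,6-trienoic acid, and the (Z)-C8(=O)–C7=C11(CH3)–C12H2OH unit back to a 3-methylfuran fused at C7–C8 (singlet-oxygen unmasking; the furan ring fixes the Z geometry).
2. Enabling feature: in ring A (C1–C2–C3–C4–C5–C10) the oxygen on C3 is 1,4 to C10, C10 neighbours the oxygenated C9 of ring B, and C15H3, C14H3 and H-10 all lie on one face of a cis-fused decalin. This is the retron of an endo [4+2] between a C5=C10 enone (C9=O) and a 2-oxy-diene C1=C2–C3(O)=C4 whose C4 substituent is held "inside".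
3. Key step: catalytic enantioselective Diels–Alder reaction of achiral 3,5-dimethylbenzofuran-4,7-dione (furan + ring B) with 4-silyloxy-2H-thiopyran. It forms C4–C5 and C1–C10 and the C4/C5/C10 stereotriad at once; the sulfur bridge is a temporary ring, later cut to C15H3 and C1H2.
4. The rigid thiabicyclo[2.2.2]octene is then used to set C9 (reduction, then inversion) and C3 (reduction); the surplus quinone oxygen at C6 is removed and Raney nickel opens the bridge.
5. Ring order: furan, then ring B (as the quinone), then ring A last (step 7); no ring of the skeleton is formed afterwards.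

Key step: step 7

Remark (numbering): eremophilane numbering is used for all bicyclic intermediates (ring A = C1–C2–C3–C4–C5–C10; ring B = C5–C6–C7–C8–C9–C10; C11 on C7 carries C13H3 and C12; C14 = CH3 on C5; C15 = CH3 on C4; β = face of C14); in the cycloaddition quinone 6 maps as C5→C5, C6→C10, C7→C9, C4→C6, and diene 9 (atoms primed) as C3′→C4, C4′→C3, C5′→C2, C6′→C1, C2′→C15.

**Route**

Step 1
Reactants: 1 2-methoxy-4-methylphenol (creosol); 2 chloroacetone
Product: 3 1-(2-methoxy-4-methylphenoxy)propan-2-one
Conditions: K2CO3, KI (cat.), acetone, reflux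
Reagents that add atoms: none
Why: Williamson ether synthesis (SN2 of the phenoxide on the activated α-chloroketone); no stereocentre is involved.

Step 2
Reactants: 3 1-(2-methoxy-4-methylphenoxy)propan-2-one
Product: 4 7-methoxy-3,5-dimethyl-1-benzofuran
Conditions: Amberlyst-15, toluene, reflux (Dean–Stark)
Reagents that add atoms: none
Why: Acid-catalysed cyclodehydration of an aryloxyacetone (intramolecular Friedel–Crafts hydroxyalkylation at the only free position ortho to the ether oxygen, then loss of water) should give the 3-methylbenzofuran.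

Step 3
Reactants: 4 7-methoxy-3,5-dimethyl-1-benzofuran
Product: 5 3,5-dimethyl-1-benzofuran-7-ol
Conditions: BBr3, CH2Cl2, −78 → 0 °C; then H2O
Reagents that add atoms: none
Why: Lewis-acid cleavage of the aryl methyl ether (BBr3 demethylation), which the benzofuran should tolerate at low temperature.

Step 4
Reactants: 5 3,5-dimethyl-1-benzofuran-7-ol
Product: 6 3,5-dimethyl-1-benzofuran-4,7-dione
Conditions: (KSO3)2NO (2.2 equiv), KH2PO4, acetone/H2O, 0 °C → rt
Reagents that add atoms: Fremy's salt (potassium nitrosodisulfonate), [K+].[K+].[O]N(S(=O)(=O)[O-])S(=O)(=O)[O-]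
Why: Teuber oxidation: Fremy's radical converts a phenol with a free para position into the p-quinone, here the 4,7-dione.

Step 5
Reactants: 7 tetrahydro-4H-thiopyran-4-one
Product: 8 2,3-dihydro-4H-thiopyran-4-one
Conditions: NCS, pyridine, CH2Cl2, 0 °C → rt
Reagents that add atoms: none
Why: S-chlorination, Pummerer-type α-chlorination and loss of HCl (sulfide to vinyl sulfide dehydrogenation) should give the vinylogous thioester.

Step 6
Reactants: 8 2,3-dihydro-4H-thiopyran-4-one
Product: 9 triisopropyl(2H-thiopyran-4-yloxy)silane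
Conditions: TIPSOTf, Et3N, CH2Cl2, 0 °C
Reagents that add atoms: triisopropylsilyl triflate, CC(C)[Si](OS(=O)(=O)C(F)(F)F)(C(C)C)C(C)C
Why: Soft enolisation and O-silylation at the only enolisable position (C3) gives the cross-conjugated 2-silyloxy diene, locked s-cis by the ring; it is used freshly prepared.

Step 7
Reactants: 6 3,5-dimethyl-1-benzofuran-4,7-dione; 9 triisopropyl(2H-thiopyran-4-yloxy)silane
Product: 10 1β,15-epithio-3-(triisopropylsilyloxy)-10βH-furanoeremophil-2-ene-6,9-dione (endo adduct; C14, H-10 and the C15–S–C1 bridge all β)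
Conditions: B-(o-tolyl)oxazaborolidinium triflimide from α,α-diphenylprolinol (20 mol %, the antipode that leaves the C5-Re/C6-Si face of bound 6 open), CH2Cl2, −78 → −40 °C
Reagents that add atoms: none
Why: Normal-demand endo [4+2] cycloaddition, concerted but asynchronous (C4–C5 bond advanced), between the catalyst-bound C5=C6 bond of 6 and the electron-rich 1-thio-3-silyloxy diene of 9; the closest known reaction type is the cationic-oxazaborolidine-catalysed enantioselective Diels–Alder reaction of methyl-substituted 1,4-quinones with 2-silyloxy-1,3-dienes, combined with the established use of 2H-thiopyrans as cyclic (Z)-diene equivalents. Ring A (C1–C2–C3–C4–C5–C10) is closed in the suprafacial–suprafacial [4π+2π] mode by the two new bonds C4–C5 and C1–C10, and the same two bonds complete the temporary 2-thiabicyclo[2.2.2]octene. C5 and C10 should emerge cis because both bonds form on one face of the ring alkene; C4 is fixed relative to C5 by the endo transition state (quinone ring under the diene, CH2–S bridge anti), which puts C15 on the face of C14 and H-10 because the thiopyran ring forces the future methyl into the inside position of the diene; C1 is a temporary centre. The absolute configuration comes from the catalyst, which must shield the C5-Si/C6-Re face of the bound quinone. Site selectivity is secured because C5=C6 is the only quinonoid alkene (the other is part of the furan), and regioselectivity because the catalyst can bind only the C7 carbonyl (lone pair syn to C6–H free, whereas C4=O is flanked by two methyl groups and is a deactivated vinylogous ester), so the nucleophilic diene terminus C3′ attacks the methyl-bearing β-carbon C5 and the sulfur-bearing C6′ bonds to C6, both donors of the diene reinforcing this orientation. The angular methyl blocks aromatisation of the adduct, and the step needs high endo and facial selectivity, both typical of quinone dienophiles under this catalysis.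

Step 8
Reactants: 10 1β,15-epithio-3-(triisopropylsilyloxy)-10βH-furanoeremophil-2-ene-6,9-dione
Product: 11 1β,15-epithio-3-(triisopropylsilyloxy)-10βH-furanoeremophil-2-ene-6α,9α-diol
Conditions: LiAlH4, THF, −78 → 0 °C
Reagents that add atoms: none
Why: Hydride reduction of both furyl ketones; attack on C9=O should come from the exposed convex β face (the α face lies under the C2=C3 bridge), giving the 9α-alcohol, while the configuration formed at C6 (drawn α) is irrelevant because that oxygen is removed in step 11.

Step 9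
Reactants: 11 1β,15-epithio-3-(triisopropylsilyloxy)-10βH-furanoeremophil-2-ene-6α,9α-diol
Product: 12 9β-acetoxy-1β,15-epithio-3-(triisopropylsilyloxy)-10βH-furanoeremophil-2-en-6α-ol
Conditions: PPh3, DIAD, AcOH, toluene, 0 °C → rt
Reagents that add atoms: acetic acid, CC(=O)O
Why: Mitsunobu reaction: only the 2-furylcarbinol at C9 can undergo SN2 (the 6-OH is neopentyl), and backside entry of acetate from the open β face should invert C9 to the required 9β configuration, cis to H-10.

Step 10
Reactants: 12 9β-acetoxy-1β,15-epithio-3-(triisopropylsilyloxy)-10βH-furanoeremophil-2-en-6α-ol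
Product: 13 O-[9β-acetoxy-1β,15-epithio-3-(triisopropylsilyloxy)-10βH-furanoeremophil-2-en-6α-yl] S-methyl dithiocarbonate
Conditions: NaHMDS, THF, −78 °C; CS2; MeI, −78 → 0 °C
Reagents that add atoms: carbon disulfide, S=C=S; iodomethane, CI
Why: Xanthate formation (alkoxide addition to CS2, then S-methylation) on the remaining neopentyl 6-OH; no β-hydrogen is available for Chugaev elimination.

Step 11
Reactants: 13 O-[9β-acetoxy-1β,15-epithio-3-(triisopropylsilyloxy)-10βH-furanoeremophil-2-en-6α-yl] S-methyl dithiocarbonate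
Product: 14 9β-acetoxy-1β,15-epithio-3-(triisopropylsilyloxy)-10βH-furanoeremophil-2-ene
Conditions: Bu3SnH, Et3B (cat.), air, toluene, rt
Reagents that add atoms: none
Why: Barton–McCombie deoxygenation through the furan-stabilised C6 radical should remove the surplus quinone oxygen without touching the sulfide bridge or the C9 acetate.

Step 12
Reactants: 14 9β-acetoxy-1β,15-epithio-3-(triisopropylsilyloxy)-10βH-furanoeremophil-2-ene
Product: 16 9β-acetoxy-1β,15-epithio-10βH-furanoeremophilan-3α-ol, via bridged 3-ketone 15 (not isolated)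
Conditions: TBAF, AcOH, THF, 0 °C; then NaBH4 (excess), MeOH, −40 °C
Reagents that add atoms: none
Why: Buffered fluoride cleavage of the silyl enol ether (buffering avoids β-elimination of sulfur), then borohydride reduction of the bicyclo[2.2.2]octanone, where hydride should enter from the face of the CH2–S bridge, away from endo-fused ring B, giving the 3α-alcohol trans to C15; the bridgehead C4 cannot epimerise.

Step 13
Reactants: 16 9β-acetoxy-1β,15-epithio-10βH-furanoeremophilan-3α-ol
Product: 17 9β-acetoxy-10βH-furanoeremophilan-3α-ol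
Conditions: Raney Ni (W-2, deactivated in refluxing acetone), EtOH, rt
Reagents that add atoms: none
Why: Raney nickel hydrogenolysis of both C–S bonds turns C15 into the β-methyl on C4 and C1 into CH2 without touching a stereocentre, completing the (Z)-diene-equivalent tactic; deactivated nickel at room temperature is chosen to spare the furan and the furfuryl acetate.

Step 14
Reactants: 18 (E)-non-3-en-2-one; 19 triethyl (E)-4-phosphonocrotonate
Product: 20 ethyl (2E,4E,6E)-5-methyldodeca-2,4,6-trienoate
Conditions: LiHMDS, THF, −78 → 0 °C; minor 4Z isomer removed by chromatography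
Reagents that add atoms: none
Why: Vinylogous Horner–Wadsworth–Emmons olefination of the methyl ketone forms the trisubstituted C4=C5 bond, the all-E isomer being the expected major and thermodynamic product.

Step 15
Reactants: 20 ethyl (2E,4E,6E)-5-methyldodeca-2,4,6-trienoate
Product: 21 (2E,4E,6E)-5-methyldodeca-2,4,6-trienoic acid
Conditions: LiOH, THF/MeOH/H2O, rt; then aq. HCl
Reagents that add atoms: lithium hydroxide, [Li+].[OH-]
Why: Saponification of the ethyl ester; the conjugated triene is stable to aqueous hydroxide.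

Step 16
Reactants: 17 9β-acetoxy-10βH-furanoeremophilan-3α-ol; 21 (2E,4E,6E)-5-methyldodeca-2,4,6-trienoic acid
Product: 23 9β-acetoxy-10βH-furanoeremophilan-3α-yl (2E,4E,6E)-5-methyldodeca-2,4,6-trienoate, via mixed anhydride 22 (not isolated)
Conditions: 2,4,6-Cl3C6H2COCl, Et3N, THF, rt; then 17, DMAP, toluene, rt
Reagents that add atoms: none
Why: Yamaguchi esterification: the 3α-alcohol attacks the trienoyl carbonyl of the mixed anhydride under DMAP catalysis, with retention at C3.

Step 17
Reactants: 23 9β-acetoxy-10βH-furanoeremophilan-3α-yl (2E,4E,6E)-5-methyldodeca-2,4,6-trienoate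
Product: 25 9β-acetoxy-8,12-dioxo-10βH-eremophil-7(11)Z-en-3α-yl (2E,4E,6E)-5-methyldodeca-2,4,6-trienoate, via furan endoperoxide 24 (not isolated)
Conditions: O2, hν (visible), tetraphenylporphyrin (cat.), CH2Cl2, −78 °C; then Me2S, −78 → 0 °C
Reagents that add atoms: dioxygen, O=O
Why: [4+2] addition of singlet oxygen across C8/C12 of the trialkylfuran (expected to be far faster than attack on the ester-deactivated triene) and reduction of the endoperoxide by Me2S give the cis-enedione, so the C7=C11 geometry (C12 cis to C8) is inherited from the furan ring; the 9-acetate prevents cyclisation of a free hydroxyl onto C12.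

Step 18
Reactants: 25 9β-acetoxy-8,12-dioxo-10βH-eremophil-7(11)Z-en-3α-yl (2E,4E,6E)-5-methyldodeca-2,4,6-trienoate
Product: 26 9β-acetoxy-12-hydroxy-8-oxo-10βH-eremophil-7(11)Z-en-3α-yl (2E,4E,6E)-5-methyldodeca-2,4,6-trienoate
Conditions: LiAlH(Ot-Bu)3, THF, −78 °C
Reagents that add atoms: none
Why: Chemoselective 1,2-reduction of the aldehyde in the presence of the hindered tetrasubstituted enone and two esters by a bulky, mild alkoxyaluminium hydride at low temperature.

Step 19
Reactants: 26 9β-acetoxy-12-hydroxy-8-oxo-10βH-eremophil-7(11)Z-en-3α-yl (2E,4E,6E)-5-methyldodeca-2,4,6-trienoate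
Product: 27 (3R,4R,5R,9R,10S)-9β,12-dihydroxy-8-oxo-10βH-eremophil-7(11)Z-en-3α-yl (2E,4E,6E)-5-methyldodeca-2,4,6-trienoate (target)
Conditions: K2CO3 (cat.), MeOH, 0 °C; neutral work-up
Reagents that add atoms: none
Why: Base-catalysed methanolysis of the α-keto-activated acetate, which should be far more electrophilic than the hindered conjugated trienoate; acid is avoided because the (Z)-γ-hydroxy enone can cyclodehydrate to a furan, and the 9β-hydroxyl is expected to be the equatorial, more stable epimer.

**Compound list**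

1 | 2-methoxy-4-methylphenol (creosol) | COc1cc(C)ccc1O | starting material
2 | chloroacetone | CC(=O)CCl | starting material
3 | 1-(2-methoxy-4-methylphenoxy)propan-2-one | COc1cc(C)ccc1OCC(C)=O | intermediate
4 | 7-methoxy-3,5-dimethyl-1-benzofuran | COc1cc(C)cc2c(C)coc12 | intermediate
5 | 3,5-dimethyl-1-benzofuran-7-ol | Oc1cc(C)cc2c(C)coc12 | intermediate
6 | 3,5-dimethyl-1-benzofuran-4,7-dione | O=C1C=C(C)C(=O)c2c(C)coc12 | intermediate
7 | tetrahydro-4H-thiopyran-4-one | O=C1CCSCC1 | starting material
8 | 2,3-dihydro-4H-thiopyran-4-one | O=C1CCSC=C1 | intermediate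
9 | triisopropyl(2H-thiopyran-4-yloxy)silane | CC(C)[Si](OC1=CCSC=C1)(C(C)C)C(C)C | intermediate
10 | 1β,15-epithio-3-(triisopropylsilyloxy)-10βH-furanoeremophil-2-ene-6,9-dione (endo adduct) | CC(C)[Si](OC1=C[C@H]2SC[C@@H]1[C@@]3(C)C(=O)c4c(C)coc4C(=O)[C@@H]23)(C(C)C)C(C)C | intermediate
11 | 1β,15-epithio-3-(triisopropylsilyloxy)-10βH-furanoeremophil-2-ene-6α,9α-diol (C6 configuration inconsequential) | CC(C)[Si](OC1=C[C@H]2SC[C@@H]1[C@@]3(C)[C@@H](O)c4c(C)coc4[C@@H](O)[C@@H]23)(C(C)C)C(C)C | intermediate
12 | 9β-acetoxy-1β,15-epithio-3-(triisopropylsilyloxy)-10βH-furanoeremophil-2-en-6α-ol | CC(C)[Si](OC1=C[C@H]2SC[C@@H]1[C@@]3(C)[C@@H](O)c4c(C)coc4[C@H](OC(C)=O)[C@@H]23)(C(C)C)C(C)C | intermediate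
13 | O-[9β-acetoxy-1β,15-epithio-3-(triisopropylsilyloxy)-10βH-furanoeremophil-2-en-6α-yl] S-methyl dithiocarbonate | CC(C)[Si](OC1=C[C@H]2SC[C@@H]1[C@@]3(C)[C@@H](OC(=S)SC)c4c(C)coc4[C@H](OC(C)=O)[C@@H]23)(C(C)C)C(C)C | intermediate
14 | 9β-acetoxy-1β,15-epithio-3-(triisopropylsilyloxy)-10βH-furanoeremophil-2-ene | CC(C)[Si](OC1=C[C@H]2SC[C@@H]1[C@@]3(C)Cc4c(C)coc4[C@H](OC(C)=O)[C@@H]23)(C(C)C)C(C)C | intermediate
15 | 9β-acetoxy-1β,15-epithio-10βH-furanoeremophilan-3-one | O=C1C[C@H]2SC[C@@H]1[C@@]3(C)Cc4c(C)coc4[C@H](OC(C)=O)[C@@H]23 | intermediate (not isolated)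
16 | 9β-acetoxy-1β,15-epithio-10βH-furanoeremophilan-3α-ol | O[C@@H]1C[C@H]2SC[C@@H]1[C@@]3(C)Cc4c(C)coc4[C@H](OC(C)=O)[C@@H]23 | intermediate
17 | 9β-acetoxy-10βH-furanoeremophilan-3α-ol | O[C@@H]1CC[C@@H]2[C@@H](OC(C)=O)c3occ(C)c3C[C@]2(C)[C@H]1C | intermediate
18 | (E)-non-3-en-2-one | CCCCC/C=C/C(C)=O | starting material
19 | triethyl (E)-4-phosphonocrotonate | CCOC(=O)/C=C/CP(=O)(OCC)OCC | starting material
20 | ethyl (2E,4E,6E)-5-methyldodeca-2,4,6-trienoate | CCCCC/C=C/C(C)=C/C=C/C(=O)OCC | intermediate
21 | (2E,4E,6E)-5-methyldodeca-2,4,6-trienoic acid | CCCCC/C=C/C(C)=C/C=C/C(=O)O | intermediate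
22 | (2E,4E,6E)-5-methyldodeca-2,4,6-trienoic 2,4,6-trichlorobenzoic anhydride | CCCCC/C=C/C(C)=C/C=C/C(=O)OC(=O)c1c(Cl)cc(Cl)cc1Cl | intermediate (not isolated)
23 | 9β-acetoxy-10βH-furanoeremophilan-3α-yl (2E,4E,6E)-5-methyldodeca-2,4,6-trienoate | CCCCC/C=C/C(C)=C/C=C/C(=O)O[C@@H]1CC[C@@H]2[C@@H](OC(C)=O)c3occ(C)c3C[C@]2(C)[C@H]1C | intermediate
24 | 8,12-epidioxide (furan endoperoxide) of 23; peroxide bridge on either face, both converge on 25 | CCCCC/C=C/C(C)=C/C=C/C(=O)O[C@@H]1CC[C@@H]2[C@@H](OC(C)=O)C34OOC(O3)C(C)=C4C[C@]2(C)[C@H]1C | intermediate (not isolated)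
25 | 9β-acetoxy-8,12-dioxo-10βH-eremophil-7(11)Z-en-3α-yl (2E,4E,6E)-5-methyldodeca-2,4,6-trienoate | CCCCC/C=C/C(C)=C/C=C/C(=O)O[C@@H]1CC[C@@H]2[C@@H](OC(C)=O)C(=O)/C(=C(/C)C=O)C[C@]2(C)[C@H]1C | intermediate
26 | 9β-acetoxy-12-hydroxy-8-oxo-10βH-eremophil-7(11)Z-en-3α-yl (2E,4E,6E)-5-methyldodeca-2,4,6-trienoate | CCCCC/C=C/C(C)=C/C=C/C(=O)O[C@@H]1CC[C@@H]2[C@@H](OC(C)=O)C(=O)/C(=C(/C)CO)C[C@]2(C)[C@H]1C | intermediate
27 | (3R,4R,5R,9R,10S)-9β,12-dihydroxy-8-oxo-10βH-eremophil-7(11)Z-en-3α-yl (2E,4E,6E)-5-methyldodeca-2,4,6-trienoate | CCCCC/C=C/C(C)=C/C=C/C(=O)O[C@@H]1CC[C@@H]2[C@@H](O)C(=O)/C(=C(/C)CO)C[C@]2(C)[C@H]1C | target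

**Step count and risks**

Total step count: 19. Longest linear sequence: 15 steps (steps 1–4, 7–13, 16–19); the diene (steps 5–6) and the acid (steps 14–15) are side branches.

Steps most likely to fail:

Step 7. The bond to the methyl-bearing quinone carbon is slow to form, and the Lewis-acid-activated quinone may instead abstract hydride from C2′ of the thiopyran or trigger desilylative Michael addition; enantiofacial discrimination may also be modest. Fallback: 6 and 9 are combined without any Lewis acid (toluene, 80 °C, or 10–12 kbar in CH2Cl2 at rt), where the endo and regiochemical preferences inherent to the partners still operate. This gives the racemate, that is 10 together with its mirror image ent-10 F1. The enantiomers are separated by preparative chromatography on a chiral stationary phase, and the route is re-entered at 10.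

Step 9. The oxyphosphonium salt may not form at the concave, hindered hydroxyl, backside displacement may be slow, or H-10 may be lost by elimination. Fallback from 11: Cl3CCN and catalytic DBU (CH2Cl2, 0 °C) convert the 9α-hydroxyl into the 9α-O-trichloroacetimidate of 11 F2 (the neopentyl 6-OH should not compete). F2 is then stirred with acetic acid in CH2Cl2 at −20 → 0 °C. Ionisation gives the furan-stabilised C9 cation, which acetate should capture on the open β face (the α face is covered by the C2=C3 bridge), giving 12, where the route is rejoined. This replaces SN2 inversion by ionisation with face-selective capture.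

Step 17. The trienoate may undergo competing ene or [4+2] photooxygenation, and the product may be over-oxidised. Fallback from 17, before any triene is present: photooxygenation (O2, hν, tetraphenylporphyrin, CH2Cl2, −78 °C) gives the furan endoperoxide of 17 F3, which Me2S reduces in the same flask to the hydroxy (Z)-keto-enal F4. LiAlH(Ot-Bu)3 (THF, −78 °C) reduces the aldehyde to the 3α,12-diol F5. TBSCl and imidazole (CH2Cl2, 0 °C) silylate only the primary allylic hydroxyl, giving the 12-O-TBS ether F6. Esterification of the remaining 3α-OH with 21 under the conditions of step 16 gives the trienoate F7. Pyridine-buffered HF·pyridine (THF, 0 °C) removes the silyl group, and the route is rejoined at 26.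

Further compounds
F1 | step 7 | ent-10, mirror image of adduct 10 | CC(C)[Si](OC1=C[C@@H]2SC[C@H]1[C@]3(C)C(=O)c4c(C)coc4C(=O)[C@H]23)(C(C)C)C(C)C
F2 | step 9 | 9α-O-trichloroacetimidate of 11 | CC(C)[Si](OC1=C[C@H]2SC[C@@H]1[C@@]3(C)[C@@H](O)c4c(C)coc4[C@@H](OC(=N)C(Cl)(Cl)Cl)[C@@H]23)(C(C)C)C(C)C
F3 | step 17 | 8,12-epidioxide (furan endoperoxide) of 17, peroxide bridge on either face | O[C@@H]1CC[C@@H]2[C@@H](OC(C)=O)C34OOC(O3)C(C)=C4C[C@]2(C)[C@H]1C
F4 | step 17 | 9β-acetoxy-3α-hydroxy-8-oxo-10βH-eremophil-7(11)Z-en-12-al | O[C@@H]1CC[C@@H]2[C@@H](OC(C)=O)C(=O)/C(=C(/C)C=O)C[C@]2(C)[C@H]1C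
F5 | step 17 | 9β-acetoxy-3α,12-dihydroxy-10βH-eremophil-7(11)Z-en-8-one | O[C@@H]1CC[C@@H]2[C@@H](OC(C)=O)C(=O)/C(=C(/C)CO)C[C@]2(C)[C@H]1C
F6 | step 17 | 9β-acetoxy-12-(tert-butyldimethylsilyloxy)-3α-hydroxy-10βH-eremophil-7(11)Z-en-8-one | O[C@@H]1CC[C@@H]2[C@@H](OC(C)=O)C(=O)/C(=C(/C)CO[Si](C)(C)C(C)(C)C)C[C@]2(C)[C@H]1C
F7 | step 17 | 9β-acetoxy-12-(tert-butyldimethylsilyloxy)-8-oxo-10βH-eremophil-7(11)Z-en-3α-yl (2E,4E,6E)-5-methyldodeca-2,4,6-trienoate | CCCCC/C=C/C(C)=C/C=C/C(=O)O[C@@H]1CC[C@@H]2[C@@H](OC(C)=O)C(=O)/C(=C(/C)CO[Si](C)(C)C(C)(C)C)C[C@]2(C)[C@H]1C
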